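**Retrosynthetic overview**

1. Target 10 ⇒ C6–CH3 bond: methyl transfer from AlMe3 to the cyclic peroxycarbenium ion 9 of methyl peroxyketal 8 (sets C6 last, on the intact ring).
2. 8 ⇒ O–C3 bond, closing the only ring (the 1,2-dioxane): catalytic asymmetric intramolecular peroxy-Michael addition of hydroperoxy ketal 7 (sets C3 and C2).
3. 7 ⇒ keto enoate 6 by perketalisation (H2O2, MeOH); 6 ⇒ C7–C8 bond: alkylation of the kinetic enolate of keto ester 3 with (2E,6E)-farnesyl bromide 4.
4. 3 ⇒ hex-5-en-2-one 1 + methyl methacrylate 2 by cross-metathesis (sets the E-enoate).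

Assumption: the SMILES is read as methyl (2R)-2-[(3S,6R)-…]propanoate with an all-E side chain; catalyst G is assumed to give the (3S) series as its (S,S) antipode, and its (R,R) antipode is used if the sense proves opposite.

Catalyst G: a C2-symmetric chiral guanidine–bis(urea) organocatalyst used as the free base. It is a 2-octadecylguanidine whose other two nitrogens each carry an (S)-1-benzyl-2-{3-[3,5-bis(trifluoromethyl)phenyl]ureido}ethyl arm.

**Step 1**
Reactants: 1 hex-5-en-2-one; 2 methyl methacrylate
Product: 3 methyl (2E)-2-methyl-6-oxohept-2-enoate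
Conditions: second-generation Grubbs catalyst RuCl2(=CHPh)(H2IMes)(PCy3) (3 mol%), 2 (5 equiv), CH2Cl2, 40 °C
Reagents that add atoms: none
Why: Olefin cross-metathesis of a terminal alkene with a 1,1-disubstituted acrylate gives the trisubstituted enoate with high E selectivity, driven by loss of ethylene; the ketone is inert and no stereocentre is formed.

**Step 2**
Reactants: 3 methyl (2E)-2-methyl-6-oxohept-2-enoate; 4 (2E,6E)-farnesyl bromide
Product: 6 methyl (2E,9E,13E)-2,10,14,18-tetramethyl-6-oxononadeca-2,9,13,17-tetraenoate, via lithium enolate 5 (not isolated)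
Conditions: LiN(iPr)2 (LDA), THF, −78 °C (3 added to the base); then 4, −78 to −30 °C
Reagents that add atoms: none
Why: Kinetic deprotonation of the methyl ketone occurs at CH3 (the enoate γ-hydrogens are far less acidic), and SN2 enolate alkylation by the allylic bromide keeps every alkene geometry; no stereocentre is formed.

**Step 3**
Reactants: 6 methyl (2E,9E,13E)-2,10,14,18-tetramethyl-6-oxononadeca-2,9,13,17-tetraenoate
Product: 7 methyl (2E,9E,13E)-6-hydroperoxy-6-methoxy-2,10,14,18-tetramethylnonadeca-2,9,13,17-tetraenoate (racemic at the ketal carbon C6)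
Conditions: urea–hydrogen peroxide (3 equiv), Sc(OTf)3 (5 mol%), MeOH, rt
Reagents that add atoms: hydrogen peroxide (as its urea adduct), OO; methanol, CO
Why: Lewis-acid-catalysed perketalisation: only the ketone forms a ketal, and methanol and H2O2 add to give the α-methoxy hydroperoxide, while the enoate and the trisubstituted alkenes are inert to neutral H2O2; the ketal carbon is a stereorandom placeholder that step 5 erases.

**Step 4**
Reactants: 7 methyl (2E,9E,13E)-6-hydroperoxy-6-methoxy-2,10,14,18-tetramethylnonadeca-2,9,13,17-tetraenoate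
Product: 8 methyl (2R)-2-[(3S)-6-methoxy-6-[(3E,7E)-4,8,12-trimethyltrideca-3,7,11-trien-1-yl]-1,2-dioxan-3-yl]propanoate (both C6 epimers)
Conditions: catalyst G (10 mol%), toluene, −20 °C
Reagents that add atoms: none
Why: Proposed new method: a catalytic asymmetric intramolecular peroxy-Michael addition. The chiral guanidine deprotonates the OOH of 7 (pKa about 12); the guanidinium holds the peroxide anion while the two urea groups bind the ester carbonyl; the terminal peroxide oxygen closes the 1,2-dioxane by 6-exo-trig attack on one face of C3 of the E-enoate (C3 = S, catalyst control for both C6 epimers of 7); the ester enolate is then protonated by the guanidinium N–H anti to the new C–O bond, which for an E-alkene gives the 2,3-syn relation (C2 = R). Closest known reaction types: the racemic amine-mediated peroxy-Michael ring closure of hydroperoxy ketals onto enoates in fluorinated alcohols, and guanidine–urea-catalysed asymmetric additions of hydroperoxide anions to enones.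

**Step 5**
Reactants: 8 methyl (2R)-2-[(3S)-6-methoxy-6-[(3E,7E)-4,8,12-trimethyltrideca-3,7,11-trien-1-yl]-1,2-dioxan-3-yl]propanoate
Product: 10 methyl (2R)-2-[(3S,6R)-6-methyl-6-[(3E,7E)-4,8,12-trimethyltrideca-3,7,11-trien-1-yl]-1,2-dioxan-3-yl]propanoate (target), via peroxycarbenium ion 9 (not isolated)
Conditions: AlMe3 (4 equiv), CH2Cl2, −78 to −20 °C
Reagents that add atoms: trimethylaluminium, C[Al](C)C
Why: Proposed new method: substitution of a cyclic peroxyketal by a methyl group through its peroxycarbenium ion. Lewis-acid ionisation of 3-alkoxy-1,2-dioxanes is established for silyl nucleophiles, and AlMe3 is the standard methyl donor for six-membered oxocarbenium ions from tetrahydropyranyl ketals, but the combination on a peroxyketal is new. AlMe3 complexes the exocyclic OMe, both C6 epimers of 8 converge on the same ion 9, and the aluminate delivers CH3 along the axial trajectory of the half-chair that keeps the C3 side chain pseudo-equatorial (chair-like transition state). The methyl therefore ends axial and cis to the C3 substituent with the polyene chain equatorial, i.e. 6R; the O–O bond and the ester are expected to survive AlMe3 at low temperature.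

**Compound list**

1 | hex-5-en-2-one | CC(=O)CCC=C | starting material
2 | methyl methacrylate | C=C(C)C(=O)OC | starting material
3 | methyl (2E)-2-methyl-6-oxohept-2-enoate | CC(=O)CC/C=C(\C)C(=O)OC | intermediate
4 | (2E,6E)-farnesyl bromide, (2E,6E)-1-bromo-3,7,11-trimethyldodeca-2,6,10-triene | BrC/C=C(\C)CC/C=C(\C)CCC=C(C)C | starting material
5 | lithium (5E)-7-methoxy-6-methyl-7-oxohepta-1,5-dien-2-olate (kinetic lithium enolate of 3, not isolated) | [Li+].[O-]C(=C)CC/C=C(\C)C(=O)OC | intermediate
6 | methyl (2E,9E,13E)-2,10,14,18-tetramethyl-6-oxononadeca-2,9,13,17-tetraenoate | COC(=O)/C(C)=C/CCC(=O)CC/C=C(\C)CC/C=C(\C)CCC=C(C)C | intermediate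
7 | methyl (2E,9E,13E)-6-hydroperoxy-6-methoxy-2,10,14,18-tetramethylnonadeca-2,9,13,17-tetraenoate, racemic at C6 | COC(=O)/C(C)=C/CCC(OC)(OO)CC/C=C(\C)CC/C=C(\C)CCC=C(C)C | intermediate
8 | methyl (2R)-2-[(3S)-6-methoxy-6-[(3E,7E)-4,8,12-trimethyltrideca-3,7,11-trien-1-yl]-1,2-dioxan-3-yl]propanoate, both C6 epimers | COC(=O)[C@H](C)[C@@H]1CCC(OC)(CC/C=C(\C)CC/C=C(\C)CCC=C(C)C)OO1 | intermediate
9 | cyclic peroxycarbenium ion of 8 (C6=O+ in the ring, C3 = S, C2 = R) as its methoxytrimethylaluminate ion pair, not isolated | COC(=O)[C@H](C)[C@@H]1CCC(CC/C=C(\C)CC/C=C(\C)CCC=C(C)C)=[O+]O1.CO[Al-](C)(C)C | intermediate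
10 | methyl (2R)-2-[(3S,6R)-6-methyl-6-[(3E,7E)-4,8,12-trimethyltrideca-3,7,11-trien-1-yl]-1,2-dioxan-3-yl]propanoate (CNP0145612.1) | COC(=O)[C@H](C)[C@@H]1CC[C@@](C)(CC/C=C(\C)CC/C=C(\C)CCC=C(C)C)OO1 | target

**Step count and risks**

Total step count: 5. Longest linear sequence: 5 (1 → 3 → 6 → 7 → 8 → 10).

The three steps most likely to fail:

Risk 1, step 4 (proposed new method). The α-methyl enoate may add slowly, the peroxy enolate may collapse to an epoxide by O–O cleavage instead of being protonated, or the ee may be low. The fallback uses known chemistry, sets out from 7 and returns at 8. Et2NH in CF3CH2OH, the established amine-mediated peroxy-Michael ring closure of hydroperoxy ketals, gives the peroxyketal as a racemate, that is 8 together with its antipodes methyl (2S)-2-[(3R)-6-methoxy-6-[(3E,7E)-4,8,12-trimethyltrideca-3,7,11-trien-1-yl]-1,2-dioxan-3-yl]propanoate F1. Preparative HPLC on a chiral stationary phase removes F1 (the C6 epimers need not be separated), and step 5 follows unchanged.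

Risk 2, step 5 (proposed new method). AlMe3 may cleave the O–O bond, ionisation may occur at the ring oxygen and open the ring, or the methyl group may enter from the other face. The fallback uses only known reactions, sets out from 6 and returns at 10, at the cost of stereocontrol.

- Wittig methylenation (Ph3P=CH2, THF) gives the 1,1-disubstituted alkene methyl (2E,9E,13E)-2,10,14,18-tetramethyl-6-methylidenenonadeca-2,9,13,17-tetraenoate F2.
- Mukaiyama–Isayama peroxysilylation (Co(acac)2, O2, Et3SiH), which takes the 1,1-disubstituted alkene in preference to the trisubstituted ones, gives the tertiary silyl peroxide methyl (2E,9E,13E)-2,6,10,14,18-pentamethyl-6-[(triethylsilyl)peroxy]nonadeca-2,9,13,17-tetraenoate F3.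
- HF·pyridine frees the hydroperoxide methyl (2E,9E,13E)-6-hydroperoxy-2,6,10,14,18-pentamethylnonadeca-2,9,13,17-tetraenoate F4.
- Et2NH in CF3CH2OH cyclises F4 to 10 together with its C6 epimer methyl (2R)-2-[(3S,6S)-6-methyl-6-[(3E,7E)-4,8,12-trimethyltrideca-3,7,11-trien-1-yl]-1,2-dioxan-3-yl]propanoate F5 and their antipodes, the (2S,3R,6S) compound F6 and the (2S,3R,6R) compound F7.
- Silica gel chromatography separates the C6 epimers and chiral-phase HPLC the enantiomers, giving 10.

Risk 3, step 2. The amide base may add to the enoate of 3 or deprotonate it at the γ-position, or the enolate may equilibrate and lose regiocontrol. The fallback reverses the order of the two C–C bond formations, sets out from 1 and returns at 6. LiN(iPr)2 in THF at −78 °C converts 1 into its kinetic enolate lithium hexa-1,5-dien-2-olate F8. Alkylation with 4 gives (8E,12E)-9,13,17-trimethyloctadeca-1,8,12,16-tetraen-5-one F9. Cross-metathesis of the terminal alkene of F9 with an excess of 2 (second-generation Grubbs catalyst RuCl2(=CHPh)(H2IMes)(PCy3), CH2Cl2, 40 °C) installs the enoate last and gives 6.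

**Further compounds**

F1 | step 4 | methyl (2S)-2-[(3R)-6-methoxy-6-[(3E,7E)-4,8,12-trimethyltrideca-3,7,11-trien-1-yl]-1,2-dioxan-3-yl]propanoate (both C6 epimers) | COC(=O)[C@@H](C)[C@H]1CCC(OC)(CC/C=C(\C)CC/C=C(\C)CCC=C(C)C)OO1
F2 | step 5 | methyl (2E,9E,13E)-2,10,14,18-tetramethyl-6-methylidenenonadeca-2,9,13,17-tetraenoate | COC(=O)/C(C)=C/CCC(=C)CC/C=C(\C)CC/C=C(\C)CCC=C(C)C
F3 | step 5 | methyl (2E,9E,13E)-2,6,10,14,18-pentamethyl-6-[(triethylsilyl)peroxy]nonadeca-2,9,13,17-tetraenoate (racemic) | COC(=O)/C(C)=C/CCC(C)(OO[Si](CC)(CC)CC)CC/C=C(\C)CC/C=C(\C)CCC=C(C)C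
F4 | step 5 | methyl (2E,9E,13E)-6-hydroperoxy-2,6,10,14,18-pentamethylnonadeca-2,9,13,17-tetraenoate (racemic) | COC(=O)/C(C)=C/CCC(C)(OO)CC/C=C(\C)CC/C=C(\C)CCC=C(C)C
F5 | step 5 | methyl (2R)-2-[(3S,6S)-6-methyl-6-[(3E,7E)-4,8,12-trimethyltrideca-3,7,11-trien-1-yl]-1,2-dioxan-3-yl]propanoate | COC(=O)[C@H](C)[C@@H]1CC[C@](C)(CC/C=C(\C)CC/C=C(\C)CCC=C(C)C)OO1
F6 | step 5 | methyl (2S)-2-[(3R,6S)-6-methyl-6-[(3E,7E)-4,8,12-trimethyltrideca-3,7,11-trien-1-yl]-1,2-dioxan-3-yl]propanoate | COC(=O)[C@@H](C)[C@H]1CC[C@](C)(CC/C=C(\C)CC/C=C(\C)CCC=C(C)C)OO1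
F7 | step 5 | methyl (2S)-2-[(3R,6R)-6-methyl-6-[(3E,7E)-4,8,12-trimethyltrideca-3,7,11-trien-1-yl]-1,2-dioxan-3-yl]propanoate | COC(=O)[C@@H](C)[C@H]1CC[C@@](C)(CC/C=C(\C)CC/C=C(\C)CCC=C(C)C)OO1
F8 | step 2 | lithium hexa-1,5-dien-2-olate | [Li+].[O-]C(=C)CCC=C
F9 | step 2 | (8E,12E)-9,13,17-trimethyloctadeca-1,8,12,16-tetraen-5-one | C=CCCC(=O)CC/C=C(\C)CC/C=C(\C)CCC=C(C)C
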